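## Analysis of the target

The target is a (2S)-flavanone: ring A is fused to the heterocyclic ring C, and C2 carries an unsubstituted phenyl ring B. Ring A is a fully substituted 1,3,5-trioxygenated benzene. It carries O1 on C8a, free hydroxyls on C5 and C7, the C4 ketone on C4a, and a 3-methylbut-2-enoyl group on C8. C6 carries a CH2 group that links it to C3 of a 6-ethyl-4-hydroxy-5-methylpyran-2-one. C2 is the only stereocentre. It is benzylic and β to the C4 ketone, so enolisation at C3 can open ring C to the chalcone and erase it. Three further weak points fix the order of events: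

- The β,β-dimethyl enone on C8 lies next to the C7 hydroxyl and can close to a 2,2-dimethylchromanone.
- The CH2 bridge joins two enolic rings and can exchange its partners by retro-Michael and Michael steps.
- The pyranone hydroxyl is about as acidic as a carboxylic acid.

The main difficulty is regiochemical: five different groups sit around ring A, and the two oxygens ortho to C4a (O1 and the C5 oxygen) must be told apart. The strategy rests on reading C5–C6–C7–C8–C8a–C4a–C4 as a folded 3,5,7-triketo ester, with C5 the ester carbon, C7, C8a and C4 the ketones, and C3=C2–Ph the styryl end. This is the same alternating oxygen pattern as in the pyranone across the bridge. Both halves can therefore be drawn as 4-hydroxypyran-2-ones joined through CH2.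

## Retrosynthetic reasoning

**25 to 24.** The two O–Si bonds, at the C7 oxygen and at the pyranone oxygen, are cut first. Silyl ethers are kept on exactly these two oxygens until the end: the C7 oxygen is the one that could add to the neighbouring enone, and the pyranone hydroxyl is the strongest acid in the molecule. The forward step needs a fluoride source that is not basic, so that C2 is left alone.

**24 to 19, 22 and 23.** The C8–acyl bond is cut next, because the 3-methylbut-2-enoyl group is the most fragile substituent and should be the last carbon unit to arrive. Cutting to aryl iodide 19, carbon monoxide 23 and alkenylstannane 22 allows a neutral palladium-catalysed coupling. An electrophilic acylation was not chosen as the main line because its Lewis acid would act on the bridge, on C2 and on the silyl ethers. The forward step must insert 23 before the alkenyl group is transferred, at a carbon flanked by O1 and the silylated C7 oxygen. Stannane 22 comes from Grignard reagent 20 and tin chloride 21.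

**19 to 17.** The C8–I bond is cut. C8 is the only free carbon of ring A and is para to the C5 hydroxyl, so iodination with 18 has one site. It must leave the enolisable C3 untouched.

**17 to 16.** The O1–C2 bond is cut, which opens ring C to chalcone 16. This is the only place where C2 is made, and it is placed after every strongly basic step. The forward oxa-Michael addition has two tasks. It must use the hydroxyl next to the unsubstituted ring carbon, so that the bridge ends on C6 and C8 stays free, and it must attack one face of the enone.

**16 to 14.** The two silyl ethers are removed in the retrosynthetic sense to give chalcone 14. The forward silylation with 15 must take the two oxygens that are not tied to the ketone by a hydrogen bond. This removes the acidic protons that would neutralise an amine catalyst and puts bulk next to the hydroxyl that must not close.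

**14 to 12, through 13.** This is the central disconnection, the C4a–C5 bond. Cutting it unfolds ring A to the open-chain triketo ester 13, whose lactone form is bis-pyranone 12. One ring and one skeletal bond are traded for a compound made from two simple pyranones. The forward step is an isomerisation that must prefer Claisen closure to every other mode of cyclisation.

**12 to 10 and 7, through 11.** The bond between the bridge CH2 and C3 of the oxoalkyl-bearing pyranone is cut. The CH2 is left on the other pyranone as Mannich base 7, which is the only partner that can become the electrophile (methylidene-dione 11). This is what makes the bridge unsymmetrical.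

**10 to 8 and 9.** The bond between the side-chain CH2 and the cinnamoyl carbonyl is cut, back to lactone 8 and Weinreb amide 9. The forward step is an acylation at the methyl group of the dianion of 8, and it must go to the carbonyl of 9 and not to its β-carbon.

**7 to 5 and 6; 5 to 3 and 4; 3 to 1 and 2.** The aminomethyl group comes from iminium salt 6. The pyranone ring of 5 is cut at C4–C5 and O1–C2 to silyl enol ether 3 and diacid chloride 4. Enol ether 3 comes from ketone 1 and silyl chloride 2.

## Alternatives that were turned down

**Alternative 1:** The aryl ether bond O1–C8a is cut, so that the oxygen stays on the side chain as a secondary alcohol and C8a carries fluorine. In the forward step the alkoxide of (3S)-1-[2-fluoro-4,6-dimethoxy-3-(3-methylbut-2-enoyl)phenyl]-3-hydroxy-3-phenylpropan-1-one A2 adds to C8a and expels fluoride. This gives (2S)-5,7-dimethoxy-8-(3-methylbut-2-enoyl)-2-phenyl-2,3-dihydrochromen-4-one A1. The carbinol C–O bond is not broken, so the configuration is kept.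

- For: the fluorine is ortho to both carbonyl groups, so the addition intermediate is doubly stabilised. O1 can form only where the fluorine was, so regiochemistry is fixed by construction. The stereocentre comes from a carbinol, which is easy to make in one configuration.
- Against: A1 still lacks the C6 side chain and carries two methyl ethers. Their cleavage needs a boron or aluminium halide in the presence of the β,β-dimethyl enone and of C2, and the bridge must then be made on the finished, fragile molecule. The alkoxide of a β-hydroxy ketone can also undergo retro-aldol cleavage or dehydration to the enone, and an enone formed this way would close without control. A benzene with fluorine between two different acyl groups needs two regiocontrolled acylations.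
- Comparison: this alternative is stronger on regiochemical certainty and on the fidelity of C2, and it makes the bridge last, which is the gentlest timing. In exchange, the chosen route builds ring A, its three oxygens and the C4a acyl group in one isomerisation, keeps every hydroxyl free or silylated, and never has to cleave an aryl methyl ether. The step count is comparable.

**Alternative 2:** Two bonds of ring A, C7–C8 and C5–C6, are cut, so that ring A is annulated onto a finished, enantiopure ring C. In the forward step the dienolate at the ring methyl of methyl (2S)-6-methyl-4-oxo-2-phenyl-2,3-dihydropyran-5-carboxylate A4 is acylated by methyl 3-(6-ethyl-4-hydroxy-5-methyl-2-oxopyran-3-yl)propanoate A5. The α-carbon of the new ketone then closes onto the ring ester and the ring aromatises. The product is (2S)-6-[(6-ethyl-4-hydroxy-5-methyl-2-oxopyran-3-yl)methyl]-5,7-dihydroxy-2-phenyl-2,3-dihydrochromen-4-one A3.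

- For: O1–C8a and C2 exist from the start, so ring C poses no regiochemical question. The bridge is an ordinary CH2 of a propanoate until ring A is aromatic, so it cannot exchange. The approach is convergent.
- Against: both bond formations need strong base on a β-alkoxy ketone. Deprotonation at C3 competes with the wanted deprotonation at the methyl group and opens ring C by β-elimination, which destroys C2. A5 carries an acidic hydroxyl and an enolisable ester, so proton transfer can quench the dienolate. The second closure is onto an ester that is part of a vinylogous carbonate and is a poor electrophile. A3 would still need acylation at C8 next to a free hydroxyl.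
- Comparison: this alternative is stronger on regiochemistry and on how the stereocentre is made. It is weaker because the stereocentre must survive the two most basic steps. The chosen route puts all strong-base chemistry before C2 exists and arrives at the silylated form of A3 (compound 17) without an annulation on a chiral substrate.

**Alternative 3:** The pyranone is cut at C4′–C5′ and O1′–C2′ and is built last. In the forward step 2-{[(2S)-5,7-dimethoxy-8-(3-methylbut-2-enoyl)-4-oxo-2-phenyl-2,3-dihydrochromen-6-yl]methyl}propanedioyl dichloride A7 acylates (Z)-trimethyl(pent-2-en-3-yloxy)silane A8 (the same compound as 3) at carbon, and the enol oxygen closes onto the second acid chloride. The product is (2S)-6-[(6-ethyl-4-hydroxy-5-methyl-2-oxopyran-3-yl)methyl]-5,7-dimethoxy-8-(3-methylbut-2-enoyl)-2-phenyl-2,3-dihydrochromen-4-one A6.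

- For: the ring synthesis is the one used in step 2. The bridge is a plain benzylic carbon of a malonate until the last ring closes, so no exchange is possible earlier. The methyl ethers fix the regiochemistry of ring A.
- Against: A7 is a diacid chloride of a monosubstituted malonic acid, which loses hydrogen halide to an acyl ketene, and the acid set free can add to the enone. The malonate unit must be attached at C6 between two methoxy groups on a pentasubstituted ring. A6 then needs double cleavage of methyl ethers with a boron halide in the presence of the lactone, the enone and C2. The sequence is linear on the chiral flavanone.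
- Comparison: this alternative is stronger on bridge integrity and regiochemistry. The chosen route is convergent, makes the pyranone first from cheap materials, and ends with a mild desilylation in place of an ether cleavage.

Key step: step 6

Remarks on the chemistry (assumptions): Weinreb amide 9 and Grignard solution 20 are taken as purchased; 9 is otherwise one amide formation away from cinnamoyl chloride. Enol ether 3 is drawn as its main (Z)-isomer; its geometry has no bearing on step 2. Locants C2 to C8a refer to the flavanone, primed locants to the chalcone ring, and C1 to C9 in step 6 to the chain of 13.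

## Route

**Step 1**
Reactants: 1 pentan-3-one; 2 chlorotrimethylsilane
Product: 3 (Z)-trimethyl(pent-2-en-3-yloxy)silane
Conditions: TMSCl, Et3N, DMF, 80 °C
Reagents that add atoms: chlorotrimethylsilane, C[Si](C)(C)Cl
Why: Silyl enol ether formation under equilibrating conditions; the ketone is symmetrical, so only one regioisomer can form, and the double-bond geometry is lost in step 2.

**Step 2**
Reactants: 3 (Z)-trimethyl(pent-2-en-3-yloxy)silane; 4 propanedioyl dichloride
Product: 5 6-ethyl-4-hydroxy-5-methylpyran-2-one
Conditions: Et2O, −78 °C → rt; H2O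
Reagents that add atoms: propanedioyl dichloride, O=C(Cl)CC(Cl)=O
Why: Pyranone synthesis from a silyl enol ether and malonyl dichloride: C-acylation at the enol carbon is followed by O-acylation of the enol oxygen by the second acid chloride, and the ring tautomerises to the 4-hydroxypyran-2-one with ethyl on C6 and methyl on C5.

**Step 3**
Reactants: 5 6-ethyl-4-hydroxy-5-methylpyran-2-one; 6 N,N-dimethylmethaniminium iodide
Product: 7 3-[(dimethylamino)methyl]-6-ethyl-4-hydroxy-5-methylpyran-2-one
Conditions: CH2Cl2, rt; then Et3N (1 equiv)
Reagents that add atoms: N,N-dimethylmethaniminium iodide (Eschenmoser's salt), C=[N+](C)C.[I-]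
Why: Mannich reaction with a preformed iminium salt at C3, the only unsubstituted nucleophilic carbon of the ring; the aprotic medium contains no free formaldehyde, which would lead to the symmetrical methylene dimer.

**Step 4**
Reactants: 8 4-hydroxy-6-methylpyran-2-one; 9 (E)-N-methoxy-N-methyl-3-phenylprop-2-enamide
Product: 10 4-hydroxy-6-[(E)-2-oxo-4-phenylbut-3-en-1-yl]pyran-2-one
Conditions: LiN(iPr)2 (2.3 equiv), THF, −78 → −40 °C; 9, −78 → 0 °C; then 1 M HCl
Reagents that add atoms: (E)-N-methoxy-N-methyl-3-phenylprop-2-enamide, CON(C)C(=O)/C=C/c1ccccc1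
Why: Dianion acylation: the second deprotonation occurs at the 6-methyl group, which is then the most nucleophilic carbon. The Weinreb amide is attacked at its carbonyl and not at the β-carbon, and its chelated adduct holds until the acid quench, so the acidic product cannot consume dianion.

**Step 5**
Reactants: 10 4-hydroxy-6-[(E)-2-oxo-4-phenylbut-3-en-1-yl]pyran-2-one; 7 3-[(dimethylamino)methyl]-6-ethyl-4-hydroxy-5-methylpyran-2-one
Product: 12 3-[(6-ethyl-4-hydroxy-5-methyl-2-oxopyran-3-yl)methyl]-4-hydroxy-6-[(E)-2-oxo-4-phenylbut-3-en-1-yl]pyran-2-one, via 3-methylidenepyran-2,4-dione 11 (not isolated)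
Conditions: 10 (1.2 equiv), AcOH (1 equiv), MeCN, 60 °C
Reagents that add atoms: compound 7, CCc1oc(=O)c(CN(C)C)c(O)c1C
Why: Alkylation through a Mannich base: on warming, 7 loses dimethylamine to give the methylidene-dione 11, which is trapped in a Michael addition by C3 of 10, the enolic carbon between its two oxygenated carbons. Only 7 can become the electrophile, so the bridge is unsymmetrical, and acetic acid holds the amine as its salt so that it cannot add to the enone.

**Step 6**
Reactants: 12 3-[(6-ethyl-4-hydroxy-5-methyl-2-oxopyran-3-yl)methyl]-4-hydroxy-6-[(E)-2-oxo-4-phenylbut-3-en-1-yl]pyran-2-one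
Product: 14 (E)-1-{3-[(6-ethyl-4-hydroxy-5-methyl-2-oxopyran-3-yl)methyl]-2,4,6-trihydroxyphenyl}-3-phenylprop-2-en-1-one, via open-chain methyl triketo ester 13 (not isolated)
Conditions: Mg(OMe)2 (8 equiv), MeOH, 65 °C; then ice-cold 2 M HCl
Reagents that add atoms: none
Why: Methoxide adds to the lactone carbonyl of the half that carries the 2-oxoalkyl chain, and the ring opens to the magnesium-chelated methyl 3,5,7-triketo ester 13. Its C6, between the C5 ketone and the cinnamoyl ketone C7, is held as a planar magnesium diketonate and attacks the ester carbon C1 in a 6-exo-trig Claisen (Dieckmann-type) closure that forms the C4a–C5 bond of the target; loss of methoxide and enolisation give the aromatic triol, which makes the step irreversible. The closest known reaction is the magnesium methoxide recyclisation of 4-hydroxy-6-(2-oxoalkyl)pyran-2-ones to acylphloroglucinols; no stereocentre is formed. Three selectivities are needed, and each has a structural reason: the aldol mode would need C2 as the nucleophile, but C2 carries the bridge, so its adduct is quaternary, cannot aromatise and reverts; the excess of base keeps C5–C6–C7 as an enolate, which takes the electrophilic character from the styryl carbon C9 and so blocks both methoxide addition and internal Michael addition of C4; and the magnesium chelate keeps the C7 oxygen outside the new ring, which is the geometry of the Claisen mode only. The ethyl-methyl pyranone may open as well, but its acidic C–H between the two ketones could only close a four-membered ring, and the ethyl CH2 that sits at the right distance is activated by one carbonyl only, so this half returns to the pyranone. The polyanionic magnesium salts cannot readily form the neutral methylidene-dione needed for exchange across the bridge. In the strongly basic medium the product stays as the open chalcone polyanion, and the cold acid quench should deliver 14 before ring C can close.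

**Step 7**
Reactants: 14 (E)-1-{3-[(6-ethyl-4-hydroxy-5-methyl-2-oxopyran-3-yl)methyl]-2,4,6-trihydroxyphenyl}-3-phenylprop-2-en-1-one; 15 chlorotri(propan-2-yl)silane
Product: 16 (E)-1-{3-[(6-ethyl-5-methyl-2-oxo-4-{[tri(propan-2-yl)silyl]oxy}pyran-3-yl)methyl]-2,6-dihydroxy-4-{[tri(propan-2-yl)silyl]oxy}phenyl}-3-phenylprop-2-en-1-one
Conditions: TIPSCl (2.1 equiv), imidazole, CH2Cl2, 0 °C
Reagents that add atoms: chlorotri(propan-2-yl)silane, CC(C)[Si](Cl)(C(C)C)C(C)C
Why: Selective O-silylation: the pyranone oxygen (carboxylate-like) and the C4′ hydroxyl (para to the ketone) are the most acidic and are not chelated, whereas the two hydroxyls ortho to the ketone are hydrogen-bonded and hindered and should not react with a bulky silyl chloride at 0 °C.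

**Step 8**
Reactants: 16 (E)-1-{3-[(6-ethyl-5-methyl-2-oxo-4-{[tri(propan-2-yl)silyl]oxy}pyran-3-yl)methyl]-2,6-dihydroxy-4-{[tri(propan-2-yl)silyl]oxy}phenyl}-3-phenylprop-2-en-1-one
Product: 17 (2S)-6-[(6-ethyl-5-methyl-2-oxo-4-{[tri(propan-2-yl)silyl]oxy}pyran-3-yl)methyl]-5-hydroxy-2-phenyl-7-{[tri(propan-2-yl)silyl]oxy}-2,3-dihydrochromen-4-one
Conditions: [3,5-bis(trifluoromethyl)phenyl]thiourea of 9-amino-9-deoxy-epi-quinine or -epi-quinidine (10 mol%, the pseudoenantiomer that gives 2S), toluene, −20 °C
Reagents that add atoms: none
Why: Organocatalytic enantioselective intramolecular oxa-Michael addition of a 2′-hydroxychalcone (6-endo-trig): the thiourea binds the ketone and the quinuclidine deprotonates the hydroxyl that closes, so the ion pair adds to one face of the β-carbon; the (2S) product corresponds to attack on the Si face, and the pseudoenantiomer of the catalyst that delivers this sense is found in a first screen. Regiochemistry: the C2′ hydroxyl is pressed into the chelate with the ketone by the neighbouring substituent and shielded by the silylated pyranone, so the enone side chain faces the open C6′ hydroxyl next to the ring C–H, which puts the bridge on C6 and leaves C8 free. The remaining C5 hydroxyl chelates the C4 ketone and holds the product against ring opening.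

**Step 9**
Reactants: 17 (2S)-6-[(6-ethyl-5-methyl-2-oxo-4-{[tri(propan-2-yl)silyl]oxy}pyran-3-yl)methyl]-5-hydroxy-2-phenyl-7-{[tri(propan-2-yl)silyl]oxy}-2,3-dihydrochromen-4-one; 18 N-iodosuccinimide
Product: 19 (2S)-6-[(6-ethyl-5-methyl-2-oxo-4-{[tri(propan-2-yl)silyl]oxy}pyran-3-yl)methyl]-5-hydroxy-8-iodo-2-phenyl-7-{[tri(propan-2-yl)silyl]oxy}-2,3-dihydrochromen-4-one
Conditions: NIS (1.05 equiv), MeCN, 0 °C, dark
Reagents that add atoms: N-iodosuccinimide, O=C1CCC(=O)N1I
Why: Electrophilic aromatic iodination: C8 is the only unsubstituted carbon of ring A, para to the free C5 hydroxyl and ortho to two further oxygens; the neutral conditions leave C2, C3 and the silyl ethers untouched.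

**Step 10**
Reactants: 20 (2-methylprop-1-en-1-yl)magnesium bromide; 21 tributyl(chloro)stannane
Product: 22 tributyl(2-methylprop-1-en-1-yl)stannane
Conditions: THF, 0 °C → rt
Reagents that add atoms: tributyl(chloro)stannane, CCCC[Sn](Cl)(CCCC)CCCC
Why: Transmetalation of an alkenyl Grignard reagent to tin, which gives the alkenylstannane with the trisubstituted double bond in place.

**Step 11**
Reactants: 19 (2S)-6-[(6-ethyl-5-methyl-2-oxo-4-{[tri(propan-2-yl)silyl]oxy}pyran-3-yl)methyl]-5-hydroxy-8-iodo-2-phenyl-7-{[tri(propan-2-yl)silyl]oxy}-2,3-dihydrochromen-4-one; 22 tributyl(2-methylprop-1-en-1-yl)stannane; 23 carbon monoxide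
Product: 24 (2S)-6-[(6-ethyl-5-methyl-2-oxo-4-{[tri(propan-2-yl)silyl]oxy}pyran-3-yl)methyl]-5-hydroxy-8-(3-methylbut-2-enoyl)-2-phenyl-7-{[tri(propan-2-yl)silyl]oxy}-2,3-dihydrochromen-4-one
Conditions: CO (3 bar), Pd2(dba)3 (5 mol%), AsPh3 (20 mol%), CuI (10 mol%), 1,4-dioxane, 70 °C
Reagents that add atoms: tributyl(2-methylprop-1-en-1-yl)stannane, CCCC[Sn](CCCC)(CCCC)C=C(C)C; carbon monoxide, [C-]#[O+]
Why: Carbonylative Stille coupling: zerovalent palladium inserts into the C8–I bond, carbon monoxide inserts into the hindered aryl–palladium bond, and the alkenyl group is then transferred from tin before reductive elimination. No acid or base is present, so ring C, the bridge and the silyl ethers should persist, and with the C7 oxygen silylated the new enone has no neighbouring hydroxyl that could add to it.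

**Step 12**
Reactants: 24 (2S)-6-[(6-ethyl-5-methyl-2-oxo-4-{[tri(propan-2-yl)silyl]oxy}pyran-3-yl)methyl]-5-hydroxy-8-(3-methylbut-2-enoyl)-2-phenyl-7-{[tri(propan-2-yl)silyl]oxy}-2,3-dihydrochromen-4-one
Product: 25 (2S)-6-[(6-ethyl-4-hydroxy-5-methyl-2-oxopyran-3-yl)methyl]-5,7-dihydroxy-8-(3-methylbut-2-enoyl)-2-phenyl-2,3-dihydrochromen-4-one
Conditions: HF·pyridine, THF, 0 °C → rt
Reagents that add atoms: none
Why: Fluoride cleavage of two vinylogous silyl esters under weakly acidic conditions; the freed C7 hydroxyl is held in a hydrogen bond to the C8 carbonyl, which keeps the alkene on the O1 side and away from it, and the absence of base protects C2.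

## Compound list

1 | pentan-3-one | CCC(=O)CC | starting material
2 | chlorotrimethylsilane | C[Si](C)(C)Cl | starting material
3 | (Z)-trimethyl(pent-2-en-3-yloxy)silane | C/C=C(\O[Si](C)(C)C)CC | intermediate
4 | propanedioyl dichloride (malonyl dichloride) | O=C(Cl)CC(Cl)=O | starting material
5 | 6-ethyl-4-hydroxy-5-methylpyran-2-one | CCc1oc(=O)cc(O)c1C | intermediate
6 | N,N-dimethylmethaniminium iodide | C=[N+](C)C.[I-] | starting material
7 | 3-[(dimethylamino)methyl]-6-ethyl-4-hydroxy-5-methylpyran-2-one | CCc1oc(=O)c(CN(C)C)c(O)c1C | intermediate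
8 | 4-hydroxy-6-methylpyran-2-one | Cc1cc(O)cc(=O)o1 | starting material
9 | (E)-N-methoxy-N-methyl-3-phenylprop-2-enamide | CON(C)C(=O)/C=C/c1ccccc1 | starting material
10 | 4-hydroxy-6-[(E)-2-oxo-4-phenylbut-3-en-1-yl]pyran-2-one | O=C(Cc1cc(O)cc(=O)o1)/C=C/c1ccccc1 | intermediate
11 | 6-ethyl-5-methyl-3-methylidenepyran-2,4-dione | C=C1C(=O)OC(CC)=C(C)C1=O | intermediate (not isolated)
12 | 3-[(6-ethyl-4-hydroxy-5-methyl-2-oxopyran-3-yl)methyl]-4-hydroxy-6-[(E)-2-oxo-4-phenylbut-3-en-1-yl]pyran-2-one | CCc1oc(=O)c(Cc2c(O)cc(CC(=O)/C=C/c3ccccc3)oc2=O)c(O)c1C | intermediate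
13 | methyl (E)-2-[(6-ethyl-4-hydroxy-5-methyl-2-oxopyran-3-yl)methyl]-3,5,7-trioxo-9-phenylnon-8-enoate (C2 racemic and labile) | COC(=O)C(Cc1c(O)c(C)c(CC)oc1=O)C(=O)CC(=O)CC(=O)/C=C/c1ccccc1 | intermediate (not isolated)
14 | (E)-1-{3-[(6-ethyl-4-hydroxy-5-methyl-2-oxopyran-3-yl)methyl]-2,4,6-trihydroxyphenyl}-3-phenylprop-2-en-1-one | CCc1oc(=O)c(Cc2c(O)cc(O)c(C(=O)/C=C/c3ccccc3)c2O)c(O)c1C | intermediate
15 | chlorotri(propan-2-yl)silane | CC(C)[Si](Cl)(C(C)C)C(C)C | starting material
16 | (E)-1-{3-[(6-ethyl-5-methyl-2-oxo-4-{[tri(propan-2-yl)silyl]oxy}pyran-3-yl)methyl]-2,6-dihydroxy-4-{[tri(propan-2-yl)silyl]oxy}phenyl}-3-phenylprop-2-en-1-one | CCc1oc(=O)c(Cc2c(O[Si](C(C)C)(C(C)C)C(C)C)cc(O)c(C(=O)/C=C/c3ccccc3)c2O)c(O[Si](C(C)C)(C(C)C)C(C)C)c1C | intermediate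
17 | (2S)-6-[(6-ethyl-5-methyl-2-oxo-4-{[tri(propan-2-yl)silyl]oxy}pyran-3-yl)methyl]-5-hydroxy-2-phenyl-7-{[tri(propan-2-yl)silyl]oxy}-2,3-dihydrochromen-4-one | CCc1oc(=O)c(Cc2c(O[Si](C(C)C)(C(C)C)C(C)C)cc3c(c2O)C(=O)C[C@@H](c2ccccc2)O3)c(O[Si](C(C)C)(C(C)C)C(C)C)c1C | intermediate
18 | N-iodosuccinimide | O=C1CCC(=O)N1I | starting material
19 | (2S)-6-[(6-ethyl-5-methyl-2-oxo-4-{[tri(propan-2-yl)silyl]oxy}pyran-3-yl)methyl]-5-hydroxy-8-iodo-2-phenyl-7-{[tri(propan-2-yl)silyl]oxy}-2,3-dihydrochromen-4-one | CCc1oc(=O)c(Cc2c(O[Si](C(C)C)(C(C)C)C(C)C)c(I)c3c(c2O)C(=O)C[C@@H](c2ccccc2)O3)c(O[Si](C(C)C)(C(C)C)C(C)C)c1C | intermediate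
20 | (2-methylprop-1-en-1-yl)magnesium bromide | CC(C)=C[Mg]Br | starting material
21 | tributyl(chloro)stannane | CCCC[Sn](Cl)(CCCC)CCCC | starting material
22 | tributyl(2-methylprop-1-en-1-yl)stannane | CCCC[Sn](CCCC)(CCCC)C=C(C)C | intermediate
23 | carbon monoxide | [C-]#[O+] | starting material
24 | (2S)-6-[(6-ethyl-5-methyl-2-oxo-4-{[tri(propan-2-yl)silyl]oxy}pyran-3-yl)methyl]-5-hydroxy-8-(3-methylbut-2-enoyl)-2-phenyl-7-{[tri(propan-2-yl)silyl]oxy}-2,3-dihydrochromen-4-one | CCc1oc(=O)c(Cc2c(O[Si](C(C)C)(C(C)C)C(C)C)c(C(=O)C=C(C)C)c3c(c2O)C(=O)C[C@@H](c2ccccc2)O3)c(O[Si](C(C)C)(C(C)C)C(C)C)c1C | intermediate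
25 | (2S)-6-[(6-ethyl-4-hydroxy-5-methyl-2-oxopyran-3-yl)methyl]-5,7-dihydroxy-8-(3-methylbut-2-enoyl)-2-phenyl-2,3-dihydrochromen-4-one | CCc1oc(=O)c(Cc2c(O)c(C(=O)C=C(C)C)c3c(c2O)C(=O)C[C@@H](c2ccccc2)O3)c(O)c1C | target

## Step count and least certain steps

Total step count: 12. Longest linear sequence: 10 steps (1, 2, 3, 5, 6, 7, 8, 9, 11, 12).

**Step 6 (key step).** The selection among the cyclisation modes may be incomplete. If the medium is not basic enough to hold the C5/C7 diketone as its enolate, methoxide or the C4 carbanion can add to the styryl carbon. Prolonged heating may let the two halves exchange across the bridge, and a slow quench may let ring C close to racemic flavanones. Fallback: the order of bridging and refolding is exchanged. Starting from 10, the same magnesium methoxide treatment, now on the unbridged pyranone for which this recyclisation is established, gives (E)-3-phenyl-1-(2,4,6-trihydroxyphenyl)prop-2-en-1-one F1. F1 is used in excess, because it has two equivalent free ring carbons, and is alkylated by Mannich base 7 under the conditions of step 5. The route is rejoined at 14.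

**Step 8.** The most likely failure is insufficient facial selectivity, because an unactivated chalcone gives the catalyst little to hold. A share of the closure may also run through the hindered hydroxyl. Fallback: regiochemistry is taken from acidity and configuration from a resolution. Starting from 16, iodination with 18 at the one free ring carbon gives (E)-1-{3-[(6-ethyl-5-methyl-2-oxo-4-{[tri(propan-2-yl)silyl]oxy}pyran-3-yl)methyl]-2,6-dihydroxy-5-iodo-4-{[tri(propan-2-yl)silyl]oxy}phenyl}-3-phenylprop-2-en-1-one F2. In F2 the hydroxyl that has to close is ortho to iodine and is the more acidic of the two. An achiral tertiary amine (DABCO, toluene) closes it to racemic 6-[(6-ethyl-5-methyl-2-oxo-4-{[tri(propan-2-yl)silyl]oxy}pyran-3-yl)methyl]-5-hydroxy-8-iodo-2-phenyl-7-{[tri(propan-2-yl)silyl]oxy}-2,3-dihydrochromen-4-one F3. Asymmetric transfer hydrogenation with RhCl(Cp*)[(R,R)-TsDPEN] or its enantiomer (HCO2H/Et3N), chosen so that the (2R)-ketone is the one reduced, converts that enantiomer into (2R,4R)-6-[(6-ethyl-5-methyl-2-oxo-4-{[tri(propan-2-yl)silyl]oxy}pyran-3-yl)methyl]-8-iodo-2-phenyl-7-{[tri(propan-2-yl)silyl]oxy}-3,4-dihydro-2H-chromene-4,5-diol F4. The (2S)-ketone is left unreduced and is 19, so the route is rejoined at 19 and step 9 is skipped.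

**Step 5.** Retro-Michael loss of either ring from the product can lead to exchange and symmetrical dimers. The enolic C3 of either pyranone can also add to the enone of 10. Fallback: the bridge is made before the enone exists. Starting from 8, which is cheap and can be used in large excess to outrun exchange, and 7, the conditions of step 5 give 3-[(6-ethyl-4-hydroxy-5-methyl-2-oxopyran-3-yl)methyl]-4-hydroxy-6-methylpyran-2-one F5. Its trianion (LiN(iPr)2, 3.3 equiv) is acylated with 9 as in step 4; the ring methyl group should be deprotonated in preference to the CH2 of the ethyl group. The route is rejoined at 12.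

**Step 11.** Acyl transfer may be slow at a carbon flanked by O1 and a silyloxy group. The results would be coupling without insertion of carbon monoxide, or loss of iodine by reduction. Fallback: electrophilic acylation on the unprotected ring. Starting from 17, HF·pyridine gives (2S)-6-[(6-ethyl-4-hydroxy-5-methyl-2-oxopyran-3-yl)methyl]-5,7-dihydroxy-2-phenyl-2,3-dihydrochromen-4-one F6. A Friedel–Crafts acylation with 3-methylbut-2-enoyl chloride and AlCl3 (CH2Cl2/PhNO2, 0 °C) then leads directly to 25. The aluminium chelate between the C7 oxygen and the new carbonyl should keep the alkene turned away from that oxygen.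

## Further compounds

F1 | step 6 | (E)-3-phenyl-1-(2,4,6-trihydroxyphenyl)prop-2-en-1-one | O=C(/C=C/c1ccccc1)c1c(O)cc(O)cc1O
F2 | step 8 | (E)-1-{3-[(6-ethyl-5-methyl-2-oxo-4-{[tri(propan-2-yl)silyl]oxy}pyran-3-yl)methyl]-2,6-dihydroxy-5-iodo-4-{[tri(propan-2-yl)silyl]oxy}phenyl}-3-phenylprop-2-en-1-one | CCc1oc(=O)c(Cc2c(O[Si](C(C)C)(C(C)C)C(C)C)c(I)c(O)c(C(=O)/C=C/c3ccccc3)c2O)c(O[Si](C(C)C)(C(C)C)C(C)C)c1C
F3 | step 8 | racemic 6-[(6-ethyl-5-methyl-2-oxo-4-{[tri(propan-2-yl)silyl]oxy}pyran-3-yl)methyl]-5-hydroxy-8-iodo-2-phenyl-7-{[tri(propan-2-yl)silyl]oxy}-2,3-dihydrochromen-4-one | CCc1oc(=O)c(Cc2c(O[Si](C(C)C)(C(C)C)C(C)C)c(I)c3c(c2O)C(=O)CC(c2ccccc2)O3)c(O[Si](C(C)C)(C(C)C)C(C)C)c1C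
F4 | step 8 | (2R,4R)-6-[(6-ethyl-5-methyl-2-oxo-4-{[tri(propan-2-yl)silyl]oxy}pyran-3-yl)methyl]-8-iodo-2-phenyl-7-{[tri(propan-2-yl)silyl]oxy}-3,4-dihydro-2H-chromene-4,5-diol | CCc1oc(=O)c(Cc2c(O[Si](C(C)C)(C(C)C)C(C)C)c(I)c3c(c2O)[C@H](O)C[C@H](c2ccccc2)O3)c(O[Si](C(C)C)(C(C)C)C(C)C)c1C
F5 | step 5 | 3-[(6-ethyl-4-hydroxy-5-methyl-2-oxopyran-3-yl)methyl]-4-hydroxy-6-methylpyran-2-one | CCc1oc(=O)c(Cc2c(O)cc(C)oc2=O)c(O)c1C
F6 | step 11 | (2S)-6-[(6-ethyl-4-hydroxy-5-methyl-2-oxopyran-3-yl)methyl]-5,7-dihydroxy-2-phenyl-2,3-dihydrochromen-4-one | CCc1oc(=O)c(Cc2c(O)cc3c(c2O)C(=O)C[C@@H](c2ccccc2)O3)c(O)c1C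
A1 | alternative 1 | (2S)-5,7-dimethoxy-8-(3-methylbut-2-enoyl)-2-phenyl-2,3-dihydrochromen-4-one | O=C1C[C@@H](c2ccccc2)Oc2c(C(=O)C=C(C)C)c(OC)cc(OC)c12
A2 | alternative 1 | (3S)-1-[2-fluoro-4,6-dimethoxy-3-(3-methylbut-2-enoyl)phenyl]-3-hydroxy-3-phenylpropan-1-one | O=C(C[C@H](O)c1ccccc1)c1c(F)c(C(=O)C=C(C)C)c(OC)cc1OC
A3 | alternative 2 | (2S)-6-[(6-ethyl-4-hydroxy-5-methyl-2-oxopyran-3-yl)methyl]-5,7-dihydroxy-2-phenyl-2,3-dihydrochromen-4-one | O=C1C[C@@H](c2ccccc2)Oc2cc(O)c(Cc3c(O)c(C)c(CC)oc3=O)c(O)c12
A4 | alternative 2 | methyl (2S)-6-methyl-4-oxo-2-phenyl-2,3-dihydropyran-5-carboxylate | COC(=O)C1=C(C)O[C@H](c2ccccc2)CC1=O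
A5 | alternative 2 | methyl 3-(6-ethyl-4-hydroxy-5-methyl-2-oxopyran-3-yl)propanoate | COC(=O)CCc1c(O)c(C)c(CC)oc1=O
A6 | alternative 3 | (2S)-6-[(6-ethyl-4-hydroxy-5-methyl-2-oxopyran-3-yl)methyl]-5,7-dimethoxy-8-(3-methylbut-2-enoyl)-2-phenyl-2,3-dihydrochromen-4-one | CCc1oc(=O)c(Cc2c(OC)c(C(=O)C=C(C)C)c3c(c2OC)C(=O)C[C@@H](c2ccccc2)O3)c(O)c1C
A7 | alternative 3 | 2-{[(2S)-5,7-dimethoxy-8-(3-methylbut-2-enoyl)-4-oxo-2-phenyl-2,3-dihydrochromen-6-yl]methyl}propanedioyl dichloride | O=C(Cl)C(Cc1c(OC)c(C(=O)C=C(C)C)c2c(c1OC)C(=O)C[C@@H](c1ccccc1)O2)C(Cl)=O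
A8 | alternative 3 | (Z)-trimethyl(pent-2-en-3-yloxy)silane | C/C=C(\O[Si](C)(C)C)CC
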